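**Plan**
- Retrosynthesis: the carbocycle of the 7-oxabicyclo[4.1.0]hept-3-ene is cut at C1'–C6' and C2'–C3' (retro-Diels–Alder to furan and vinylene carbonate, after re-bridging C3' and C6' through a temporary oxygen). The C1'–C11 bond is cut to an ent-drimanylmethyl cerium reagent and a bicyclic ketone. The decalin goes back to andrographolide.
- Enabling feature: C3' (vinyl CH) and C6' (oxirane CH) stand 1,4 across the six-membered ring and flank C1'/C2', which carry cis oxygens (oxirane O on C1', OH on C2'). The ring is therefore an opened 7-oxanorbornene: furan α-carbons = C3'/C6', Z-enediol carbonate = C1'/C2'.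
- Forward order: Diels–Alder gives the carbocycle as a meso oxanorbornene; it is desymmetrised and oxidised, and the decalin is added at C1'. E1cB opening of the O-bridge then reveals the cyclohexenone; oxirane closure, hydroxymethylation at C4' and carbonyl reduction at C5' follow.
- Decalin: andrographolide supplies C4, C5, C9, C10 and C19 in the required ent-series. Ozonolysis, enol triflate formation and cuprate coupling set the Δ7 8-methyl alkene; C3 is deoxygenated, C19 oxidised, and the side chain degraded to CH2I.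
- Stereochemistry of the ring: endo Diels–Alder (cis C1'–O/C2'–O), enantioselective silylation (absolute configuration), exo addition at C1', SN2 inversion at C6', hydride delivery anti to the oxirane at C5'.

Key step: step 1

Assumption: locants C1'–C6' follow 7-oxabicyclo[4.1.0]hept-3-ene numbering of the target (C1' quaternary oxirane carbon, C2' its CHOH neighbour, C3' vinyl CH, C4' C–CH2OH, C5' second CHOH, C6' oxirane CH); the decalin keeps labdane locants (C3, C4, C7–C12, C17, C19). The same locants are used for all intermediates.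

**Route**

Step 1
Reactants: 1 furan; 2 vinylene carbonate
Product: 3 meso endo adduct, cis-7-oxabicyclo[2.2.1]hept-5-ene-2,3-diyl carbonate (carbonate oxygens anti to the O-bridge)
Conditions: furan (5 equiv, neat), 1.2 GPa, 25 °C, 24 h (alternatively sealed tube, 120 °C); endo isomer separated by crystallisation
Reagents that add atoms: none
Why: Concerted suprafacial [4π+2π] Diels–Alder cycloaddition of furan (through C2 and C5) with the Z-enediol carbonate, the long-known furan–vinylene carbonate reaction being the direct precedent. It closes the six-membered carbocycle in an intermolecular cycloaddition mode, both new σ-bonds (C3'–C2' and C6'–C1') forming in one transition state, and leaves the ring bridged by the furan oxygen. C1' and C2' become cis because the dienophile adds suprafacially with retention of its Z geometry, and the bridgeheads are fixed by the bridge; the adduct is meso, so no absolute control is needed here. The selectivity required is endo over exo, which should follow from the Alder endo rule under kinetic control at high pressure and ambient temperature, where cycloreversion of the furan adduct is suppressed. Any exo isomer is removed by crystallisation and can be returned to the pool by thermal cycloreversion.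

Step 2
Reactants: 3 endo carbonate adduct
Product: 4 meso (1R,2R,3S,4S)-7-oxabicyclo[2.2.1]hept-5-ene-2,3-diol (both OH endo)
Conditions: K2CO3 (cat.), MeOH, 0 → 23 °C
Reagents that add atoms: none
Why: Base-catalysed transesterification of the cyclic carbonate with methanol should release the cis-diol without touching the strained allylic ether bridge.

Step 3
Reactants: 4 meso diol
Product: 5 (1R,2S,3S,4S)-3-[(tert-butyldimethylsilyl)oxy]-7-oxabicyclo[2.2.1]hept-5-en-2-ol
Conditions: TBSCl (2 equiv), DIPEA, (S)-N-[(R)-3,3-dimethylbutan-2-yl]-3,3-dimethyl-2-{[(1-methylimidazol-2-yl)methyl]amino}butanamide or its enantiomer (30 mol %, the antipode that silylates the hydroxyl on the S-configured carbinol C3 of 4), THF, −40 °C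
Reagents that add atoms: tert-butyldimethylsilyl chloride CC(C)(C)[Si](C)(C)Cl
Why: Catalytic enantioselective silylation of a meso 1,2-diol, in which the hydrogen-bonding N-methylimidazole catalyst should deliver silicon to one enantiotopic hydroxyl and thereby fix the absolute configuration of all ring stereocentres; a silyl ether is used because it cannot racemise by 1,2-acyl migration.

Step 4
Reactants: 5 mono-silyl ether
Product: 6 (1R,3R,4S)-3-[(tert-butyldimethylsilyl)oxy]-7-oxabicyclo[2.2.1]hept-5-en-2-one (OTBS endo)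
Conditions: Dess–Martin periodinane, NaHCO3, CH2Cl2, 0 → 23 °C
Reagents that add atoms: none
Why: Dess–Martin oxidation of the remaining secondary alcohol should give the α-silyloxy ketone under buffered, non-epimerising conditions.

Step 5
Reactants: 7 andrographolide
Product: 8 3,19-O-isopropylidene-andrographolide
Conditions: 2,2-dimethoxypropane, PPTS (cat.), toluene–DMSO, 40 °C
Reagents that add atoms: 2,2-dimethoxypropane COC(C)(C)OC
Why: Acid-catalysed transacetalisation, in which the equatorial 3-OH and the axial C19 CH2OH form the six-membered 3,19-acetonide.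

Step 6
Reactants: 8 acetonide
Product: 10 3,19-O-isopropylidene-8-oxo C12 carboxylic acid (C9–CH2–CO2H, C17 and C13–C16 removed), via keto aldehyde 9 (not isolated)
Conditions: O3, CH2Cl2–MeOH (4:1), −78 °C; Me2S, −78 → 23 °C; then NaClO2, NaH2PO4, 2-methyl-2-butene, t-BuOH–H2O, 0 → 23 °C
Reagents that add atoms: ozone [O-][O+]=O; sodium chlorite [Na+].[O-]Cl=O
Why: Ozonolysis should cleave both the exocyclic C8=C17 methylene (to the C8 ketone) and the C12=C13 alkylidene-lactone bond (to the C12 aldehyde), and Pinnick oxidation then gives the acid; C9, now α to the ketone, keeps its configuration because the equatorial side chain is the thermodynamic epimer.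

Step 7
Reactants: 10 keto acid
Product: 11 methyl ester of 10
Conditions: TMSCHN2, toluene–MeOH (4:1), 0 °C
Reagents that add atoms: trimethylsilyldiazomethane C[Si](C)(C)C=[N+]=[N-]
Why: O-methylation of the carboxylic acid masks C12 for the following enolate chemistry.

Step 8
Reactants: 11 keto ester
Product: 12 Δ7 enol triflate (C8–OTf), methyl ester, 3,19-acetonide
Conditions: KHMDS (1.1 equiv), THF, −78 °C; PhNTf2, −78 → 0 °C
Reagents that add atoms: N-phenyl-bis(trifluoromethanesulfonimide) O=S(=O)(N(c1ccccc1)S(=O)(=O)C(F)(F)F)C(F)(F)F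
Why: Kinetic deprotonation of the ketone should occur at the unhindered C7 methylene rather than at the tertiary C9–H or the less acidic ester α-CH2, and O-triflation fixes the Δ7 enol triflate.

Step 9
Reactants: 12 enol triflate
Product: 13 methyl 3,19-O-isopropylidene-13,14,15,16-tetranor-ent-labd-7-en-12-oate (8-methyl, Δ7)
Conditions: Me2CuLi (4 equiv), THF, −20 → 0 °C
Reagents that add atoms: lithium dimethylcuprate [Li+].C[Cu-]C
Why: Enol triflate–cuprate cross-coupling should install the C8 methyl group and hence the trisubstituted Δ7 alkene with complete positional control, the methyl ester being inert to the cuprate.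

Step 10
Reactants: 13 acetonide ester
Product: 14 methyl 3,19-dihydroxy-13,14,15,16-tetranor-ent-labd-7-en-12-oate
Conditions: AcOH–H2O–THF (3:1:1), 40 °C
Reagents that add atoms: none
Why: Mild aqueous acid should hydrolyse the acetonide to the 3,19-diol without isomerising the trisubstituted alkene.

Step 11
Reactants: 14 diol
Product: 15 3-hydroxy-19-oic acid (C12 methyl ester retained)
Conditions: TEMPO (20 mol %), PhI(OAc)2 (2.5 equiv), MeCN–H2O (1:1), 23 °C
Reagents that add atoms: water O
Why: Oxoammonium (TEMPO) oxidation in wet acetonitrile takes a primary alcohol through the aldehyde hydrate to the acid and should spare the hindered secondary 3-OH.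

Step 12
Reactants: 15 hydroxy acid
Product: 16 19-allyl 12-methyl diester, 3-OH free
Conditions: allyl bromide, KHCO3, DMF, 23 °C
Reagents that add atoms: allyl bromide C=CCBr
Why: O-alkylation of the hindered C19 carboxylate sidesteps acyl substitution at the neopentyl carbonyl, and the allyl ester can later be removed with Pd(0) in the presence of the oxirane.

Step 13
Reactants: 16 hydroxy diester
Product: 17 3-O-(imidazol-1-ylthiocarbonyl) derivative of 16
Conditions: 1,1'-thiocarbonyldiimidazole, DMAP (cat.), 1,2-dichloroethane, 70 °C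
Reagents that add atoms: 1,1'-thiocarbonyldiimidazole S=C(n1ccnc1)n1ccnc1
Why: Thioacylation of the 3-OH provides the substrate for Barton–McCombie deoxygenation.

Step 14
Reactants: 17 thiocarbonyl derivative
Product: 18 19-allyl 12-methyl 13,14,15,16-tetranor-ent-labd-7-ene-12,19-dioate
Conditions: Bu3SnH, AIBN (cat.), toluene, 100 °C
Reagents that add atoms: none
Why: Barton–McCombie deoxygenation, in which the stannyl radical adds to the thiocarbonyl, the C3–O bond fragments and the secondary radical is reduced by the tin hydride.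

Step 15
Reactants: 18 diester
Product: 19 C12 carboxylic acid with the C19 allyl ester retained
Conditions: LiOH·H2O (1.5 equiv), THF–H2O (3:1), 0 → 23 °C; then 1 M HCl to pH 3
Reagents that add atoms: lithium hydroxide [Li+].[OH-]
Why: Saponification should be selective for the unhindered CH2CO2Me over the neopentyl, axial allyl ester at C19.

Step 16
Reactants: 19 acid
Product: 21 allyl 11-iodo-ent-drim-7-en-19-oate (C9–CH2I), via thiohydroxamate ester 20 (not isolated)
Conditions: N-hydroxypyridine-2-thione, DCC, DMAP (cat.), CH2Cl2, dark, 23 °C; then CHI3 (3 equiv), hν (tungsten lamp), 30 °C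
Reagents that add atoms: iodoform IC(I)I; N-hydroxypyridine-2-thione On1ccccc1=S (atoms kept only in 20)
Why: Barton decarboxylative iodination, in which photolysis of the thiohydroxamate ester gives the C11 primary radical after loss of CO2, and this radical should abstract iodine from iodoform faster than it can cyclise onto the Δ7 alkene.

Step 17
Reactants: 21 iodide; 6 bicyclic ketone
Product: 24 tertiary alcohol (C1'–OH endo, C1'–CH2–decalin exo, C2'–OTBS endo, O-bridge between C3' and C6'), via alkyllithium 22 (not isolated), via organocerium 23 (not isolated)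
Conditions: 21, t-BuLi (2.1 equiv), Et2O–pentane, −100 °C; anhydrous CeCl3, THF, −78 °C; then 6, −78 °C; aq. NH4Cl
Reagents that add atoms: tert-butyllithium [Li]C(C)(C)C (Li only in 22); cerium(III) chloride Cl[Ce](Cl)Cl (Ce and Cl only in 23)
Why: Iodine–lithium exchange, transmetalation to the weakly basic organocerium and 1,2-addition to the ketone, which should occur from the exo face (the face of the oxygen bridge), so that the new C1' hydroxyl is endo and cis to the C2' silyl ether while cerium suppresses enolisation of the α-silyloxy ketone.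

Step 18
Reactants: 24 tertiary alcohol
Product: 27 C1',C5'-diol (C5'–OH endo, C4' now CH2), via dimethylsilyl ether 25 (not isolated), via cyclic siloxane 26 (not isolated)
Conditions: (HMe2Si)2NH (neat), NH4Cl (cat.), 60 °C, then evaporation; Karstedt catalyst (1 mol % Pt), toluene, 60 °C; then KF, KHCO3, 30 % H2O2, THF–MeOH, 40 °C
Reagents that add atoms: hydrogen peroxide OO; 1,1,3,3-tetramethyldisilazane C[SiH](C)N[SiH](C)C (atoms kept only in 25 and 26)
Why: Intramolecular hydrosilylation of a homoallylic alcohol (5-exo, Pt catalysis) should deliver silicon from the endo C1' oxygen to the nearer alkene carbon C5', and Tamao–Fleming oxidation replaces silicon by hydroxyl with retention, which singles out C5' rather than C4' for oxidation.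

Step 19
Reactants: 27 diol
Product: 28 C5' ketone (7-oxanorbornan-2-one type), tertiary C1'–OH free
Conditions: Dess–Martin periodinane, NaHCO3, CH2Cl2, 0 → 23 °C
Reagents that add atoms: none
Why: Dess–Martin oxidation converts the secondary C5' alcohol into the ketone while the tertiary alcohol is inert.

Step 20
Reactants: 28 bicyclic ketone
Product: 30 C6' mesylate of the 6'-hydroxycyclohex-3'-en-5'-one, via hydroxy enone 29 (not isolated)
Conditions: DBU (1.1 equiv), CH2Cl2, 0 °C; then Et3N, MsCl, −20 °C
Reagents that add atoms: methanesulfonyl chloride CS(=O)(=O)Cl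
Why: E1cB β-elimination of the bridging alkoxide from the ketone enolate (base-induced opening of a 7-oxanorbornan-2-one) should give the enone with the former bridge oxygen left on C6' trans to the C1' hydroxyl, and the secondary alcohol is then mesylated selectively over the tertiary one.

Step 21
Reactants: 30 mesylate
Product: 31 epoxy enone (C1'–C6' oxirane cis to C2'–OTBS, C5' ketone, C3'=C4')
Conditions: K2CO3, MeOH, 0 °C
Reagents that add atoms: none
Why: Intramolecular Williamson reaction (3-exo-tet), in which the tertiary C1' alkoxide displaces the α-keto mesylate at C6' with inversion so that the oxirane forms on the face of the C1'–O bond, cis to the C2' silyloxy group.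

Step 22
Reactants: 31 epoxy enone
Product: 32 4'-(hydroxymethyl) epoxy enone
Conditions: aq. HCHO (37 %), imidazole (1 equiv), THF–H2O (1:1), 23 °C
Reagents that add atoms: formaldehyde C=O
Why: Morita–Baylis–Hillman reaction of the cyclic enone with formaldehyde should place the hydroxymethyl group on C4', the α-carbon of the enone.

Step 23
Reactants: 32 hydroxymethyl enone
Product: 33 epoxy diol (C5'–OH cis to the oxirane), C2'–OTBS and allyl ester retained
Conditions: NaBH4, CeCl3·7H2O, MeOH, −78 °C
Reagents that add atoms: none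
Why: Luche 1,2-reduction, in which hydride should attack the carbonyl anti to the adjacent oxirane oxygen (Felkin-type and steric control) and give the C5' alcohol cis to the epoxide.

Step 24
Reactants: 33 protected epoxy diol
Product: 35 target acid CNP0458871.1, via silyl ether acid 34 (not isolated)
Conditions: Pd(PPh3)4 (5 mol %), morpholine (3 equiv), THF, 23 °C; then TBAF (3 equiv), AcOH (3 equiv), THF, 0 → 23 °C; pH 4 phosphate work-up
Reagents that add atoms: none
Why: Pd(0)-catalysed deallylation (Tsuji–Trost, morpholine as allyl acceptor) frees the hindered acid without acyl substitution and buffered fluoride removes the silyl ether, the oxirane being neither allylic to the ring alkene nor able to undergo Payne rearrangement with its cis hydroxyls.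

**Compound list**

1 | furan | c1ccoc1 | starting material
2 | vinylene carbonate (1,3-dioxol-2-one) | O=C1OC=CO1 | starting material
3 | meso endo adduct, cis-7-oxabicyclo[2.2.1]hept-5-ene-2,3-diyl carbonate (oxygens anti to the O-bridge) | O=C1O[C@@H]2[C@@H]3C=C[C@@H](O3)[C@@H]2O1 | intermediate
4 | meso (1R,2R,3S,4S)-7-oxabicyclo[2.2.1]hept-5-ene-2,3-diol (both OH endo) | O[C@@H]1[C@@H]2C=C[C@@H](O2)[C@@H]1O | intermediate
5 | (1R,2S,3S,4S)-3-[(tert-butyldimethylsilyl)oxy]-7-oxabicyclo[2.2.1]hept-5-en-2-ol | CC(C)(C)[Si](C)(C)O[C@@H]1[C@@H]2C=C[C@@H](O2)[C@@H]1O | intermediate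
6 | (1R,3R,4S)-3-[(tert-butyldimethylsilyl)oxy]-7-oxabicyclo[2.2.1]hept-5-en-2-one | CC(C)(C)[Si](C)(C)O[C@@H]1[C@@H]2C=C[C@@H](O2)C1=O | intermediate
7 | andrographolide | C=C1CC[C@H]2[C@@](C)(CC[C@@H](O)[C@@]2(C)CO)[C@@H]1C/C=C1\[C@H](O)COC1=O | starting material
8 | 3,19-O-isopropylidene-andrographolide | C=C1CC[C@H]2[C@@](C)(CC[C@H]3OC(C)(C)OC[C@@]23C)[C@@H]1C/C=C1\[C@H](O)COC1=O | intermediate
9 | 3,19-O-isopropylidene-8-oxo C12 aldehyde (C9–CH2–CHO) | O=C1CC[C@H]2[C@@](C)(CC[C@H]3OC(C)(C)OC[C@@]23C)[C@@H]1CC=O | intermediate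
10 | 3,19-O-isopropylidene-8-oxo C12 carboxylic acid | O=C1CC[C@H]2[C@@](C)(CC[C@H]3OC(C)(C)OC[C@@]23C)[C@@H]1CC(=O)O | intermediate
11 | methyl ester of 10 | O=C1CC[C@H]2[C@@](C)(CC[C@H]3OC(C)(C)OC[C@@]23C)[C@@H]1CC(=O)OC | intermediate
12 | Δ7 enol triflate (C8–OTf), methyl ester, 3,19-acetonide | O=S(=O)(OC1=CC[C@H]2[C@@](C)(CC[C@H]3OC(C)(C)OC[C@@]23C)[C@@H]1CC(=O)OC)C(F)(F)F | intermediate
13 | methyl 3,19-O-isopropylidene-13,14,15,16-tetranor-ent-labd-7-en-12-oate | CC1=CC[C@H]2[C@@](C)(CC[C@H]3OC(C)(C)OC[C@@]23C)[C@@H]1CC(=O)OC | intermediate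
14 | methyl 3,19-dihydroxy-13,14,15,16-tetranor-ent-labd-7-en-12-oate | CC1=CC[C@H]2[C@@](C)(CC[C@@H](O)[C@@]2(C)CO)[C@@H]1CC(=O)OC | intermediate
15 | 3-hydroxy-19-oic acid, C12 methyl ester | CC1=CC[C@H]2[C@@](C)(CC[C@@H](O)[C@@]2(C)C(=O)O)[C@@H]1CC(=O)OC | intermediate
16 | 19-allyl 12-methyl 3-hydroxy diester | CC1=CC[C@H]2[C@@](C)(CC[C@@H](O)[C@@]2(C)C(=O)OCC=C)[C@@H]1CC(=O)OC | intermediate
17 | 3-O-(imidazol-1-ylthiocarbonyl) derivative of 16 | CC1=CC[C@H]2[C@@](C)(CC[C@@H](OC(=S)n3ccnc3)[C@@]2(C)C(=O)OCC=C)[C@@H]1CC(=O)OC | intermediate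
18 | 19-allyl 12-methyl 13,14,15,16-tetranor-ent-labd-7-ene-12,19-dioate | CC1=CC[C@H]2[C@@](C)(CCC[C@@]2(C)C(=O)OCC=C)[C@@H]1CC(=O)OC | intermediate
19 | C12 carboxylic acid, C19 allyl ester | CC1=CC[C@H]2[C@@](C)(CCC[C@@]2(C)C(=O)OCC=C)[C@@H]1CC(=O)O | intermediate
20 | thiohydroxamate (N-acyloxypyridine-2-thione) ester of 19 | CC1=CC[C@H]2[C@@](C)(CCC[C@@]2(C)C(=O)OCC=C)[C@@H]1CC(=O)On1ccccc1=S | intermediate
21 | allyl 11-iodo-ent-drim-7-en-19-oate (C9–CH2I; CO2allyl axial, cis to the C10 methyl) | CC1=CC[C@H]2[C@@](C)(CCC[C@@]2(C)C(=O)OCC=C)[C@@H]1CI | intermediate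
22 | C11 alkyllithium from 21 | CC1=CC[C@H]2[C@@](C)(CCC[C@@]2(C)C(=O)OCC=C)[C@@H]1C[Li] | intermediate
23 | C11 alkyl(dichloro)cerium reagent | CC1=CC[C@H]2[C@@](C)(CCC[C@@]2(C)C(=O)OCC=C)[C@@H]1C[Ce](Cl)Cl | intermediate
24 | tertiary alcohol: 2-endo-hydroxy-2-exo-(decalinylmethyl)-3-endo-silyloxy-7-oxabicyclo[2.2.1]hept-5-ene | CC1=CC[C@H]2[C@@](C)(CCC[C@@]2(C)C(=O)OCC=C)[C@@H]1C[C@]1(O)[C@H]2C=C[C@H](O2)[C@H]1O[Si](C)(C)C(C)(C)C | intermediate
25 | O-dimethylsilyl ether of 24 | CC1=CC[C@H]2[C@@](C)(CCC[C@@]2(C)C(=O)OCC=C)[C@@H]1C[C@]1(O[SiH](C)C)[C@H]2C=C[C@H](O2)[C@H]1O[Si](C)(C)C(C)(C)C | intermediate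
26 | cyclic siloxane (1,2-oxasilolane joining C1'–O and C5', endo) | CC1=CC[C@H]2[C@@](C)(CCC[C@@]2(C)C(=O)OCC=C)[C@@H]1C[C@]1(O[Si]3(C)C)[C@H]2[C@@H]3C[C@H](O2)[C@H]1O[Si](C)(C)C(C)(C)C | intermediate
27 | C1',C5'-diol (C5'–OH endo) | CC1=CC[C@H]2[C@@](C)(CCC[C@@]2(C)C(=O)OCC=C)[C@@H]1C[C@]1(O)[C@H]2[C@@H](O)C[C@H](O2)[C@H]1O[Si](C)(C)C(C)(C)C | intermediate
28 | C5' ketone, bridge intact | CC1=CC[C@H]2[C@@](C)(CCC[C@@]2(C)C(=O)OCC=C)[C@@H]1C[C@]1(O)[C@H]2C(=O)C[C@H](O2)[C@H]1O[Si](C)(C)C(C)(C)C | intermediate
29 | hydroxy enone (C5' ketone, C3'=C4', C6'–OH trans to C1'–OH) | CC1=CC[C@H]2[C@@](C)(CCC[C@@]2(C)C(=O)OCC=C)[C@@H]1C[C@]1(O)[C@H](O)C(=O)C=C[C@H]1O[Si](C)(C)C(C)(C)C | intermediate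
30 | C6' mesylate of 29 | CC1=CC[C@H]2[C@@](C)(CCC[C@@]2(C)C(=O)OCC=C)[C@@H]1C[C@]1(O)[C@H](OS(C)(=O)=O)C(=O)C=C[C@H]1O[Si](C)(C)C(C)(C)C | intermediate
31 | epoxy enone (oxirane cis to C2'–OTBS) | CC1=CC[C@H]2[C@@](C)(CCC[C@@]2(C)C(=O)OCC=C)[C@@H]1C[C@]12O[C@H]1C(=O)C=C[C@H]2O[Si](C)(C)C(C)(C)C | intermediate
32 | 4'-(hydroxymethyl) epoxy enone | CC1=CC[C@H]2[C@@](C)(CCC[C@@]2(C)C(=O)OCC=C)[C@@H]1C[C@]12O[C@H]1C(=O)C(CO)=C[C@H]2O[Si](C)(C)C(C)(C)C | intermediate
33 | epoxy diol, C2'–OTBS, allyl ester | CC1=CC[C@H]2[C@@](C)(CCC[C@@]2(C)C(=O)OCC=C)[C@@H]1C[C@]12O[C@H]1[C@@H](O)C(CO)=C[C@H]2O[Si](C)(C)C(C)(C)C | intermediate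
34 | carboxylic acid with C2'–OTBS | CC1=CC[C@H]2[C@@](C)(CCC[C@@]2(C)C(=O)O)[C@@H]1C[C@]12O[C@H]1[C@@H](O)C(CO)=C[C@H]2O[Si](C)(C)C(C)(C)C | intermediate
35 | (1R,4aS,5R,8aS)-5-{[(1R,2R,5S,6S)-2,5-dihydroxy-4-(hydroxymethyl)-7-oxabicyclo[4.1.0]hept-3-en-1-yl]methyl}-1,4a,6-trimethyl-1,2,3,4,4a,5,8,8a-octahydronaphthalene-1-carboxylic acid (CNP0458871.1) | CC1=CC[C@H]2[C@@](C)(CCC[C@@]2(C)C(=O)O)[C@@H]1C[C@]12O[C@H]1[C@@H](O)C(CO)=C[C@H]2O | target

**Summary**

Total step count: 24. Longest linear sequence: 20 steps (steps 5–24, from andrographolide); the ring branch (steps 1–4) joins at step 17.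

Steps most likely to fail:

1. Step 17. The alkyllithium may attack the allyl ester before transmetalation, or the hindered addition may lose out to enolisation of the α-silyloxy ketone. Fallback: remove the electrophilic ester before the union. Starting from 21, Pd(PPh3)4/morpholine gives the iodo acid F1. Treatment with t-BuLi (3.1 equiv) generates the lithium carboxylate–alkyllithium dianion; CeCl3 and then ketone 6 should give the hydroxy acid F2. Re-esterification with allyl bromide/KHCO3 returns to 24.

2. Step 18. The crowded tertiary alcohol may resist silylation, or Si–H may be delivered to C4' instead of C5'. Fallback: oxygen is delivered to C5' by an iodocarbonate cyclisation instead. Starting from 24, KHMDS/Boc2O gives the tert-butyl carbonate F3. IBr (1 equiv, −85 °C) should form the cyclic iodocarbonate F4, the carbonate oxygen attacking C5' from the endo face with iodine exo on C4'; the carbonate-assisted strained alkene is expected to react before the decalin alkene. Bu3SnH/AIBN removes iodine to give the cyclic carbonate F5, and K2CO3/MeOH returns to diol 27.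

3. Step 22. The basic conditions may cause loss of the C2' silyloxy group with aromatisation, or the crowded enone may fail to react. Fallback: the carbon is introduced by cross-coupling. Starting from 31, α-iodination (I2, pyridine, CH2Cl2) gives the α-iodo enone F6, and Stille coupling with (tributylstannyl)methanol (Pd2(dba)3, AsPh3, 50 °C, no allyl acceptor present) returns to 32.

Further compounds
F1 | step 17 | 11-iodo-ent-drim-7-en-19-oic acid (free acid of 21) | CC1=CC[C@H]2[C@@](C)(CCC[C@@]2(C)C(=O)O)[C@@H]1CI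
F2 | step 17 | free C19 acid of tertiary alcohol 24 | CC1=CC[C@H]2[C@@](C)(CCC[C@@]2(C)C(=O)O)[C@@H]1C[C@]1(O)[C@H]2C=C[C@H](O2)[C@H]1O[Si](C)(C)C(C)(C)C
F3 | step 18 | C1'-O-tert-butyl carbonate of 24 | CC1=CC[C@H]2[C@@](C)(CCC[C@@]2(C)C(=O)OCC=C)[C@@H]1C[C@]1(OC(=O)OC(C)(C)C)[C@H]2C=C[C@H](O2)[C@H]1O[Si](C)(C)C(C)(C)C
F4 | step 18 | cyclic iodocarbonate (carbonate joining C1'–O and C5'–O endo, iodine exo on C4') | CC1=CC[C@H]2[C@@](C)(CCC[C@@]2(C)C(=O)OCC=C)[C@@H]1C[C@]1(OC(=O)O3)[C@H]2[C@@H]3[C@H](I)[C@H](O2)[C@H]1O[Si](C)(C)C(C)(C)C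
F5 | step 18 | cyclic carbonate after deiodination | CC1=CC[C@H]2[C@@](C)(CCC[C@@]2(C)C(=O)OCC=C)[C@@H]1C[C@]1(OC(=O)O3)[C@H]2[C@@H]3C[C@H](O2)[C@H]1O[Si](C)(C)C(C)(C)C
F6 | step 22 | 4'-iodo epoxy enone | CC1=CC[C@H]2[C@@](C)(CCC[C@@]2(C)C(=O)OCC=C)[C@@H]1C[C@]12O[C@H]1C(=O)C(I)=C[C@H]2O[Si](C)(C)C(C)(C)C
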